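The nine-membered carbocycle (C1–C9; C1 carries the side chain, C2 the hydroxyl, C8 and C9 the formyl groups) is opened at C1–C2. If the C9 formyl carbon C10 is written as an exocyclic methylene, C2–OH and C1 form an anti homoallylic alcohol, the signature of a γ-selective allylmetal addition. A chromium-mediated intramolecular allylation of the C2 aldehyde by a C10 allylic bromide therefore forges C1–C2, closes the ring and sets both stereocentres at once, steered by the side-chain methine C11. The precursor is an acyclic bromo dienyl aldehyde holding C11, the acetate, both trisubstituted ring alkenes and a PMB-protected C8 hydroxymethyl group; an Evans aldol reaction and an allylic transposition assemble it.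

Key step: step 16

Numbering used below: C3–C7 complete the ring (C4 bears the methyl group), C11 is the side-chain methine, C12–C17 the 4-methylpent-3-enyl chain and C18 the acetoxymethyl carbon.

Assumption: the geometry of the C1=C9 double bond of the cyclisation precursor is taken to be without consequence, because the derived allylchromium equilibrates before ring closure. Compound 29 is therefore drawn as the isomer that step 14 should favour (C11 cis to CH2Br).

Remark: the allylic bromide is generated by transposition of a secondary dienyl carbinol and the aldehyde by the last oxidation, so the two reactive termini coexist only in 29.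

**Fragment 1 (C2–C10 with C1 as aldehyde)**

Step 1
Reactants: 1 tert-butyl(but-3-yn-1-yloxy)dimethylsilane
Product: 5 (2E)-5-(tert-butyldimethylsilyloxy)-3-methylpent-2-en-1-ol, via alkenylalane 2 (not isolated), via lithium aluminate 3 (not isolated), via alkoxyaluminate 4 (not isolated)
Conditions: AlMe3, Cp2ZrCl2 (cat.), CH2Cl2, 0 °C to rt; n-BuLi, THF, −78 °C; (CH2O)n, rt; aqueous work-up
Reagents that add atoms: trimethylaluminium, C[Al](C)C (the C4 methyl group); formaldehyde as paraformaldehyde, C=O (C6 and its oxygen)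
Why: Zirconium-catalysed carboalumination adds CH3 and Al syn across the terminal alkyne with the methyl on the internal carbon, and the derived aluminate is hydroxymethylated with retention, so C6 and C3 end trans on C4=C5.

Step 2
Reactants: 5 (2E)-5-(tert-butyldimethylsilyloxy)-3-methylpent-2-en-1-ol
Product: 6 [(3E)-5-bromo-3-methylpent-3-enyloxy](tert-butyl)dimethylsilane
Conditions: CBr4, PPh3, CH2Cl2, 0 °C
Reagents that add atoms: carbon tetrabromide, BrC(Br)(Br)Br
Why: Appel bromination converts the primary allylic alcohol into the bromide through an alkoxyphosphonium ion without touching the silyl ether or the alkene geometry.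

Step 3
Reactants: 6 [(3E)-5-bromo-3-methylpent-3-enyloxy](tert-butyl)dimethylsilane; 7 prop-2-yn-1-ol
Product: 8 (5E)-8-(tert-butyldimethylsilyloxy)-6-methyloct-5-en-2-yn-1-ol
Conditions: CuI (cat.), K2CO3, Bu4NCl, DMF, rt
Reagents that add atoms: none
Why: Copper-catalysed coupling of a terminal alkyne with an allylic halide alkylates the copper acetylide at the unhindered primary carbon of 6 and gives the skipped enyne (C6–C7 bond).

Step 4
Reactants: 8 (5E)-8-(tert-butyldimethylsilyloxy)-6-methyloct-5-en-2-yn-1-ol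
Product: 9 (2Z,5E)-8-(tert-butyldimethylsilyloxy)-6-methyl-2-(tributylstannyl)octa-2,5-dien-1-ol
Conditions: Bu3SnH, [Cp*RuCl]4 (cat.), CH2Cl2, rt
Reagents that add atoms: tributyltin hydride, CCCC[SnH](CCCC)CCCC
Why: Hydroxyl-directed ruthenium-catalysed trans-hydrostannation places tin on the alkyne carbon next to the carbinol (C8) and hydrogen anti to it on C7, which fixes the C7=C8 geometry with C6 cis to the tin-bearing position.

Step 5
Reactants: 9 (2Z,5E)-8-(tert-butyldimethylsilyloxy)-6-methyl-2-(tributylstannyl)octa-2,5-dien-1-ol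
Product: 11 tributyl[(2Z,5E)-8-(tert-butyldimethylsilyloxy)-1-(4-methoxybenzyloxy)-6-methylocta-2,5-dien-2-yl]stannane, via sodium alkoxide 10 (not isolated)
Conditions: NaH, THF/DMF, 0 °C; PMBCl, Bu4NI (cat.), 0 °C to rt
Reagents that add atoms: 4-methoxybenzyl chloride, COc1ccc(CCl)cc1
Why: Williamson etherification of the sodium alkoxide proceeds under basic conditions that leave the acid-sensitive alkenylstannane intact.

Step 6
Reactants: 11 tributyl[(2Z,5E)-8-(tert-butyldimethylsilyloxy)-1-(4-methoxybenzyloxy)-6-methylocta-2,5-dien-2-yl]stannane; 12 2-bromoprop-2-en-1-ol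
Product: 13 (3E,6E)-9-(tert-butyldimethylsilyloxy)-3-[(4-methoxybenzyloxy)methyl]-7-methyl-2-methylidenenona-3,6-dien-1-ol
Conditions: Pd(PPh3)4 (cat.), CuI, CsF, DMF, 45 °C
Reagents that add atoms: none
Why: Stille cross-coupling promoted by CuI and fluoride joins C8 to C9 with retention of the alkenyl geometry (C6 cis to C9), the unhindered bromoalkene compensating for the α-substituted stannane.

Step 7
Reactants: 13 (3E,6E)-9-(tert-butyldimethylsilyloxy)-3-[(4-methoxybenzyloxy)methyl]-7-methyl-2-methylidenenona-3,6-dien-1-ol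
Product: 14 (3E,6E)-9-(tert-butyldimethylsilyloxy)-3-[(4-methoxybenzyloxy)methyl]-7-methyl-2-methylidenenona-3,6-dienal
Conditions: MnO2, CH2Cl2, rt; used at once
Reagents that add atoms: none
Why: Allylic oxidation with MnO2 converts only the primary allylic alcohol into the 2-alkenyl acrolein (C1 aldehyde) and leaves the PMB and silyl ethers untouched.

**Fragment 2 (C11–C18)**

Step 8
Reactants: 15 hex-5-enoic acid; 16 2-methylbut-2-ene
Product: 17 6-methylhept-5-enoic acid
Conditions: second-generation Grubbs catalyst RuCl2(=CHPh)(PCy3)(H2IMes) (cat.), 16 in excess, CH2Cl2, rt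
Reagents that add atoms: none
Why: Olefin cross-metathesis of a terminal alkene with excess 2-methylbut-2-ene installs the isopropylidene terminus and tolerates the free acid.

Step 9
Reactants: 17 6-methylhept-5-enoic acid; 18 (4S)-4-benzyl-1,3-oxazolidin-2-one
Product: 20 (4S)-4-benzyl-3-(6-methylhept-5-enoyl)-1,3-oxazolidin-2-one, via mixed pivalic anhydride 19 (not isolated)
Conditions: PivCl, Et3N, THF, −20 °C; LiCl, 18, −20 °C to rt
Reagents that add atoms: none
Why: N-Acylation of the oxazolidinone through the mixed anhydride gives the imide whose benzyl group will control the C11 configuration.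

**Union, cyclisation and completion**

Step 10
Reactants: 20 (4S)-4-benzyl-3-(6-methylhept-5-enoyl)-1,3-oxazolidin-2-one; 14 (3E,6E)-9-(tert-butyldimethylsilyloxy)-3-[(4-methoxybenzyloxy)methyl]-7-methyl-2-methylidenenona-3,6-dienal
Product: 23 (4S)-4-benzyl-3-{(2S,3S,5E,8E)-11-(tert-butyldimethylsilyloxy)-3-hydroxy-5-[(4-methoxybenzyloxy)methyl]-9-methyl-4-methylidene-2-(4-methylpent-3-enyl)undeca-5,8-dienoyl}-1,3-oxazolidin-2-one, via Z-boron enolate 21 (not isolated), via boron aldolate 22 (not isolated)
Conditions: Bu2BOTf, i-Pr2NEt, CH2Cl2, 0 °C; 14, −78 to 0 °C; pH 7 buffer, MeOH, H2O2, 0 °C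
Reagents that add atoms: none
Why: Evans syn-aldol reaction, in which the Z-boron enolate adds through a Zimmerman–Traxler chair on the face opposite the benzyl group, forms C11–C1, sets C11 with the configuration of the target and gives a C1 carbinol whose configuration is erased in step 14.

Step 11
Reactants: 23 syn-aldol imide
Product: 24 (2R,3S,5E,8E)-11-(tert-butyldimethylsilyloxy)-5-[(4-methoxybenzyloxy)methyl]-9-methyl-4-methylidene-2-(4-methylpent-3-enyl)undeca-5,8-diene-1,3-diol
Conditions: LiBH4, MeOH (1 equiv), THF, 0 °C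
Reagents that add atoms: none
Why: Reductive cleavage of the imide by borohydride releases the primary C18 alcohol and the recoverable auxiliary without affecting ethers or alkenes.

Step 12
Reactants: 24 C18,C1-diol
Product: 25 (2R,3S,5E,8E)-11-(tert-butyldimethylsilyloxy)-3-hydroxy-5-[(4-methoxybenzyloxy)methyl]-9-methyl-4-methylidene-2-(4-methylpent-3-enyl)undeca-5,8-dienyl acetate
Conditions: AcCl (1.1 equiv), 2,4,6-collidine, CH2Cl2, −78 °C
Reagents that add atoms: acetyl chloride, CC(=O)Cl
Why: Kinetically selective acylation of a primary alcohol beside a hindered secondary one installs the C18 acetate of the target.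

Step 13
Reactants: 25 C18 acetate with C2–OTBS
Product: 26 (2R,3S,5E,8E)-3,11-dihydroxy-5-[(4-methoxybenzyloxy)methyl]-9-methyl-4-methylidene-2-(4-methylpent-3-enyl)undeca-5,8-dienyl acetate
Conditions: HF·pyridine, pyridine, THF, 0 °C to rt
Reagents that add atoms: none
Why: Fluoride-mediated desilylation under buffered conditions frees the primary C2 hydroxyl while the acetate, the PMB ether and the acid-sensitive dienyl carbinol persist.

Step 14
Reactants: 26 C1,C2-diol
Product: 28 (2S,3Z,5E,8E)-4-(bromomethyl)-11-hydroxy-5-[(4-methoxybenzyloxy)methyl]-9-methyl-2-(4-methylpent-3-enyl)undeca-3,5,8-trienyl acetate, via alkoxysulfonium bromide 27 (not isolated)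
Conditions: NBS, Me2S, CH2Cl2, −20 to 0 °C
Reagents that add atoms: N-bromosuccinimide, O=C1CCC(=O)N1Br
Why: Corey–Kim-type allylic bromination activates the allylic C1 hydroxyl as an alkoxysulfonium ion that bromide opens at the unhindered C10 terminus (SN2'), giving the conjugated primary bromide, whereas the saturated C2 hydroxyl is returned on work-up.

Step 15
Reactants: 28 bromo alcohol
Product: 29 (2S,3Z,5E,8E)-4-(bromomethyl)-5-[(4-methoxybenzyloxy)methyl]-9-methyl-2-(4-methylpent-3-enyl)-11-oxoundeca-3,5,8-trienyl acetate (cyclisation precursor)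
Conditions: Dess–Martin periodinane, NaHCO3, CH2Cl2, 0 °C; used at once
Reagents that add atoms: none
Why: Dess–Martin oxidation gives the β,γ-unsaturated C2 aldehyde under near-neutral conditions that spare the allylic bromide and do not move the C4=C5 double bond.

Step 16
Reactants: 29 bromo dienyl aldehyde
Product: 32 (2S)-2-[(1R,2S,4E,7E)-2-hydroxy-8-[(4-methoxybenzyloxy)methyl]-4-methyl-9-methylidenecyclonona-4,7-dien-1-yl]-6-methylhept-5-enyl acetate, via allylchromium dichloride 30 (not isolated), via chromium alkoxide 31 (not isolated)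
Conditions: CrCl2 (8 equiv), THF (2 mM), rt, slow addition of 29; aqueous work-up
Reagents that add atoms: none
Why: Two equivalents of divalent chromium reduce the C10–Br bond to the allylchromium 30, whose trivalent chromium binds the C2 aldehyde oxygen so that the γ-carbon C1 adds to C2 through a six-membered chair transition state with shift of the double bond to C9=C10. The closest known reaction type is the Nozaki–Hiyama cyclisation of ω-formyl allylic bromides to medium and large carbocycles. The nine-membered ring C1–C9 is closed in a 9-exo-trig mode at high dilution. C1 and C2 are formed together: the chair places C11 and C3 equatorial, which gives the anti pair from either C1=C9 geometry because the allylchromium equilibrates by 1,3-metal shift, and the absolute sense at C1 is set by C11, whose C–H bond eclipses the allyl plane so that the aldehyde enters on the face of the acetoxymethyl arm, away from the longer chain. The step needs γ- over α-attack (both would give nine-membered rings), which the cyclic transition state with chromium on the primary C10 secures. It also needs tolerance of acetate, PMB ether and skipped diene, which the neutral conditions provide.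

Step 17
Reactants: 32 cyclononadienol
Product: 33 (2S)-2-[(1R,2S,4E,7E)-8-[(4-methoxybenzyloxy)methyl]-4-methyl-9-methylidene-2-(triethylsilyloxy)cyclonona-4,7-dien-1-yl]-6-methylhept-5-enyl acetate
Conditions: TESOTf, 2,6-lutidine, CH2Cl2, −78 °C
Reagents that add atoms: triethylsilyl triflate, CC[Si](CC)(CC)OS(=O)(=O)C(F)(F)F
Why: Silyl ether formation masks the C2 hydroxyl so that the later double oxidation and the adjustment of C9 cannot give a ketone or a bridged lactol.

Step 18
Reactants: 33 TES ether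
Product: 35 (2S)-2-[(1R,2S,4E,7E,9R)-9-(hydroxymethyl)-8-[(4-methoxybenzyloxy)methyl]-4-methyl-2-(triethylsilyloxy)cyclonona-4,7-dien-1-yl]-6-methylhept-5-enyl acetate, via alkylborane 34 (not isolated)
Conditions: 9-BBN, THF, 0 °C to rt; NaBO3·4H2O, THF/H2O, rt
Reagents that add atoms: sodium perborate, [Na+].[Na+].O[B-]1(O)OO[B-](O)(O)OO1 (oxygen of the C10 hydroxyl)
Why: Hydroboration–oxidation with 9-BBN selects the 1,1-disubstituted C9=C10 over the three trisubstituted alkenes and puts boron on C10; hydrogen should reach C9 from the outer face, on which the C11–H lies, to give 9R, and any C9 epimer is carried on because C9 is adjusted in step 20.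

Step 19
Reactants: 35 C10 alcohol
Product: 36 (2S)-2-[(1R,2S,4E,7E,9R)-8,9-bis(hydroxymethyl)-4-methyl-2-(triethylsilyloxy)cyclonona-4,7-dien-1-yl]-6-methylhept-5-enyl acetate
Conditions: DDQ, CH2Cl2/pH 7 buffer, 0 °C
Reagents that add atoms: none
Why: Oxidative cleavage of the PMB ether by DDQ in wet buffered solvent frees the allylic alcohol without affecting the TES ether, the acetate or the skipped diene, the conjugated diene having been removed in step 18.

Step 20
Reactants: 36 1,4-diol
Product: 38 (2S)-2-[(1R,2S,4E,7E,9R)-8,9-diformyl-4-methyl-2-(triethylsilyloxy)cyclonona-4,7-dien-1-yl]-6-methylhept-5-enyl acetate, via bis(alkoxysulfonium) salt 37 (not isolated)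
Conditions: (COCl)2, DMSO, CH2Cl2, −78 °C; Et3N, −78 °C to rt
Reagents that add atoms: none
Why: Double Swern oxidation activates both hydroxyls before base is added, so the 1,4-dialdehyde forms without lactol or lactone, and the labile C9–H (α to the new formyl group and allylic) can equilibrate under Et3N to the trans C1/C9 arrangement, expected to be the more stable one.

Step 21
Reactants: 38 dialdehyde TES ether
Product: 39 (2S)-2-[(1R,2S,4E,7E,9R)-8,9-diformyl-2-hydroxy-4-methylcyclonona-4,7-dien-1-yl]-6-methylhept-5-enyl acetate (target)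
Conditions: HF (48% aq.), MeCN, 0 °C
Reagents that add atoms: none
Why: Acidic fluoride desilylation removes the secondary TES ether without base, so C9 and the acetate are untouched, and the trans-disposed C2–OH and C9–CHO cannot close a lactol.

**Compound list**

1 | tert-butyl(but-3-yn-1-yloxy)dimethylsilane | C#CCCO[Si](C)(C)C(C)(C)C | starting material
2 | dimethyl[(1E)-4-(tert-butyldimethylsilyloxy)-2-methylbut-1-enyl]alane | C[Al](C)/C=C(C)/CCO[Si](C)(C)C(C)(C)C | intermediate (not isolated)
3 | lithium butyl(dimethyl)[(1E)-4-(tert-butyldimethylsilyloxy)-2-methylbut-1-enyl]aluminate | [Li+].CCCC[Al-](C)(C)/C=C(C)/CCO[Si](C)(C)C(C)(C)C | intermediate (not isolated)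
4 | lithium butyl(dimethyl)[(2E)-5-(tert-butyldimethylsilyloxy)-3-methylpent-2-enyloxy]aluminate | [Li+].CCCC[Al-](C)(C)OC/C=C(C)/CCO[Si](C)(C)C(C)(C)C | intermediate (not isolated)
5 | (2E)-5-(tert-butyldimethylsilyloxy)-3-methylpent-2-en-1-ol | OC/C=C(C)/CCO[Si](C)(C)C(C)(C)C | intermediate
6 | [(3E)-5-bromo-3-methylpent-3-enyloxy](tert-butyl)dimethylsilane | BrC/C=C(C)/CCO[Si](C)(C)C(C)(C)C | intermediate
7 | prop-2-yn-1-ol | C#CCO | starting material
8 | (5E)-8-(tert-butyldimethylsilyloxy)-6-methyloct-5-en-2-yn-1-ol | OCC#CC/C=C(C)/CCO[Si](C)(C)C(C)(C)C | intermediate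
9 | (2Z,5E)-8-(tert-butyldimethylsilyloxy)-6-methyl-2-(tributylstannyl)octa-2,5-dien-1-ol | OC/C([Sn](CCCC)(CCCC)CCCC)=C/C/C=C(C)/CCO[Si](C)(C)C(C)(C)C | intermediate
10 | sodium alkoxide of 9 | [Na+].[O-]C/C([Sn](CCCC)(CCCC)CCCC)=C/C/C=C(C)/CCO[Si](C)(C)C(C)(C)C | intermediate (not isolated)
11 | tributyl[(2Z,5E)-8-(tert-butyldimethylsilyloxy)-1-(4-methoxybenzyloxy)-6-methylocta-2,5-dien-2-yl]stannane | COc1ccc(COC/C([Sn](CCCC)(CCCC)CCCC)=C/C/C=C(C)/CCO[Si](C)(C)C(C)(C)C)cc1 | intermediate
12 | 2-bromoprop-2-en-1-ol | C=C(Br)CO | starting material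
13 | (3E,6E)-9-(tert-butyldimethylsilyloxy)-3-[(4-methoxybenzyloxy)methyl]-7-methyl-2-methylidenenona-3,6-dien-1-ol | C=C(CO)\C(COCc1ccc(OC)cc1)=C/C/C=C(C)/CCO[Si](C)(C)C(C)(C)C | intermediate
14 | (3E,6E)-9-(tert-butyldimethylsilyloxy)-3-[(4-methoxybenzyloxy)methyl]-7-methyl-2-methylidenenona-3,6-dienal (fragment 1) | C=C(C=O)\C(COCc1ccc(OC)cc1)=C/C/C=C(C)/CCO[Si](C)(C)C(C)(C)C | intermediate
15 | hex-5-enoic acid | C=CCCCC(=O)O | starting material
16 | 2-methylbut-2-ene | CC=C(C)C | starting material
17 | 6-methylhept-5-enoic acid | CC(C)=CCCCC(=O)O | intermediate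
18 | (4S)-4-benzyl-1,3-oxazolidin-2-one | O=C1N[C@@H](Cc2ccccc2)CO1 | starting material
19 | 6-methylhept-5-enoic pivalic anhydride | CC(C)=CCCCC(=O)OC(=O)C(C)(C)C | intermediate (not isolated)
20 | (4S)-4-benzyl-3-(6-methylhept-5-enoyl)-1,3-oxazolidin-2-one (fragment 2) | CC(C)=CCCCC(=O)N1[C@@H](Cc2ccccc2)COC1=O | intermediate
21 | (Z)-dibutylboron enolate of 20 | CCCCB(CCCC)O/C(=C\CCC=C(C)C)N1[C@@H](Cc2ccccc2)COC1=O | intermediate (not isolated)
22 | dibutylboron aldolate of 23 | CC(C)=CCC[C@H](C(=O)N1[C@@H](Cc2ccccc2)COC1=O)[C@H](OB(CCCC)CCCC)C(=C)\C(COCc1ccc(OC)cc1)=C/C/C=C(C)/CCO[Si](C)(C)C(C)(C)C | intermediate (not isolated)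
23 | syn-aldol imide, (2S,3S) in the acyl chain (C11 S, C1 S) | CC(C)=CCC[C@H](C(=O)N1[C@@H](Cc2ccccc2)COC1=O)[C@H](O)C(=C)\C(COCc1ccc(OC)cc1)=C/C/C=C(C)/CCO[Si](C)(C)C(C)(C)C | intermediate
24 | (2R,3S,5E,8E)-11-(tert-butyldimethylsilyloxy)-5-[(4-methoxybenzyloxy)methyl]-9-methyl-4-methylidene-2-(4-methylpent-3-enyl)undeca-5,8-diene-1,3-diol | CC(C)=CCC[C@H](CO)[C@H](O)C(=C)\C(COCc1ccc(OC)cc1)=C/C/C=C(C)/CCO[Si](C)(C)C(C)(C)C | intermediate
25 | (2R,3S,5E,8E)-11-(tert-butyldimethylsilyloxy)-3-hydroxy-5-[(4-methoxybenzyloxy)methyl]-9-methyl-4-methylidene-2-(4-methylpent-3-enyl)undeca-5,8-dienyl acetate | CC(C)=CCC[C@H](COC(C)=O)[C@H](O)C(=C)\C(COCc1ccc(OC)cc1)=C/C/C=C(C)/CCO[Si](C)(C)C(C)(C)C | intermediate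
26 | (2R,3S,5E,8E)-3,11-dihydroxy-5-[(4-methoxybenzyloxy)methyl]-9-methyl-4-methylidene-2-(4-methylpent-3-enyl)undeca-5,8-dienyl acetate | CC(C)=CCC[C@H](COC(C)=O)[C@H](O)C(=C)\C(COCc1ccc(OC)cc1)=C/C/C=C(C)/CCO | intermediate
27 | C1 alkoxydimethylsulfonium bromide of 26 | CC(C)=CCC[C@H](COC(C)=O)[C@H](O[S+](C)C)C(=C)\C(COCc1ccc(OC)cc1)=C/C/C=C(C)/CCO.[Br-] | intermediate (not isolated)
28 | (2S,3Z,5E,8E)-4-(bromomethyl)-11-hydroxy-5-[(4-methoxybenzyloxy)methyl]-9-methyl-2-(4-methylpent-3-enyl)undeca-3,5,8-trienyl acetate | CC(=O)OC[C@@H](CCC=C(C)C)/C=C(CBr)/C(COCc1ccc(OC)cc1)=C\C/C=C(C)/CCO | intermediate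
29 | (2S,3Z,5E,8E)-4-(bromomethyl)-5-[(4-methoxybenzyloxy)methyl]-9-methyl-2-(4-methylpent-3-enyl)-11-oxoundeca-3,5,8-trienyl acetate (cyclisation precursor) | CC(=O)OC[C@@H](CCC=C(C)C)/C=C(CBr)/C(COCc1ccc(OC)cc1)=C\C/C=C(C)/CC=O | intermediate
30 | C10 allylchromium dichloride derived from 29 | CC(=O)OC[C@@H](CCC=C(C)C)/C=C(C[Cr](Cl)Cl)/C(COCc1ccc(OC)cc1)=C\C/C=C(C)/CC=O | intermediate (not isolated)
31 | C2 chromium alkoxide of 32 | CC(=O)OC[C@@H](CCC=C(C)C)[C@H]1[C@@H](O[Cr](Cl)Cl)C/C(C)=C/C/C=C(/COCc2ccc(OC)cc2)C1=C | intermediate (not isolated)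
32 | (2S)-2-[(1R,2S,4E,7E)-2-hydroxy-8-[(4-methoxybenzyloxy)methyl]-4-methyl-9-methylidenecyclonona-4,7-dien-1-yl]-6-methylhept-5-enyl acetate (key-step product) | CC(=O)OC[C@@H](CCC=C(C)C)[C@H]1[C@@H](O)C/C(C)=C/C/C=C(/COCc2ccc(OC)cc2)C1=C | intermediate
33 | C2 triethylsilyl ether of 32 | CC(=O)OC[C@@H](CCC=C(C)C)[C@H]1[C@@H](O[Si](CC)(CC)CC)C/C(C)=C/C/C=C(/COCc2ccc(OC)cc2)C1=C | intermediate
34 | C10 B-alkyl-9-borabicyclo[3.3.1]nonane from 33 | CC(=O)OC[C@@H](CCC=C(C)C)[C@H]1[C@@H](O[Si](CC)(CC)CC)C/C(C)=C/C/C=C(/COCc2ccc(OC)cc2)[C@@H]1CB1C2CCCC1CCC2 | intermediate (not isolated)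
35 | (2S)-2-[(1R,2S,4E,7E,9R)-9-(hydroxymethyl)-8-[(4-methoxybenzyloxy)methyl]-4-methyl-2-(triethylsilyloxy)cyclonona-4,7-dien-1-yl]-6-methylhept-5-enyl acetate | CC(=O)OC[C@@H](CCC=C(C)C)[C@H]1[C@@H](O[Si](CC)(CC)CC)C/C(C)=C/C/C=C(/COCc2ccc(OC)cc2)[C@@H]1CO | intermediate
36 | (2S)-2-[(1R,2S,4E,7E,9R)-8,9-bis(hydroxymethyl)-4-methyl-2-(triethylsilyloxy)cyclonona-4,7-dien-1-yl]-6-methylhept-5-enyl acetate | CC(=O)OC[C@@H](CCC=C(C)C)[C@H]1[C@@H](O[Si](CC)(CC)CC)C/C(C)=C/C/C=C(/CO)[C@@H]1CO | intermediate
37 | bis(alkoxydimethylsulfonium) dichloride of 36 | CC(=O)OC[C@@H](CCC=C(C)C)[C@H]1[C@@H](O[Si](CC)(CC)CC)C/C(C)=C/C/C=C(/CO[S+](C)C)[C@@H]1CO[S+](C)C.[Cl-].[Cl-] | intermediate (not isolated)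
38 | (2S)-2-[(1R,2S,4E,7E,9R)-8,9-diformyl-4-methyl-2-(triethylsilyloxy)cyclonona-4,7-dien-1-yl]-6-methylhept-5-enyl acetate | CC(=O)OC[C@@H](CCC=C(C)C)[C@H]1[C@@H](O[Si](CC)(CC)CC)C/C(C)=C/C/C=C(/C=O)[C@@H]1C=O | intermediate
39 | (2S)-2-[(1R,2S,4E,7E,9R)-8,9-diformyl-2-hydroxy-4-methylcyclonona-4,7-dien-1-yl]-6-methylhept-5-enyl acetate | CC(=O)OC[C@@H](CCC=C(C)C)[C@H]1[C@@H](O)C/C(C)=C/C/C=C(/C=O)[C@@H]1C=O | target

Total step count: 21. Longest linear sequence: 19 steps (steps 1–7, then 10–21); steps 8–9 form the short branch.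

**Steps most likely to fail**

Step 16. The ring being formed may distort the chair transition state, so that the anti relationship between C1 and C2 is eroded or inverted. The fallback sets C2 by reduction instead of by the allylation. It sets out from 32 obtained as a mixture of C2 epimers. Dess–Martin oxidation should give the cyclononadienone F1. Reduction with NaBH4 and CeCl3·7H2O in MeOH at −78 °C should then deliver hydride to the carbonyl face away from the C1 side chain, which places the hydroxyl cis to that chain. The route is rejoined at 32.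

Step 20. Equilibration at C9 may settle on the wrong side, or the amine may move the C7=C8 double bond out of conjugation. The fallback replaces thermodynamic by kinetic control and sets out from 38 as the epimer mixture. TMSOTf and Et3N in CH2Cl2 at −78 °C should convert the C10 aldehyde into its trimethylsilyl dienol ether F2 (C9=C10, geometry not controlled). Buffered fluoride (Bu4NF/AcOH, THF, −78 °C) should then protonate C9 from the outer face of the ring. The route is rejoined at 38, and step 21 follows without base.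

Step 14. Bromide may enter at C1 without allylic transposition, or the primary C2 hydroxyl may be brominated as well. The fallback brominates before the C2 hydroxyl is unveiled and sets out from 25. MsCl and Et3N should give the allylic mesylate F3. LiBr in THF should displace it with allylic transposition to the primary bromide F4, which still carries the C2 silyl ether. Aqueous HF in MeCN should then remove the TBS group, and the route is rejoined at 28.

Further compounds
F1 | step 16 | (2S)-2-[(1R,4E,7E)-8-[(4-methoxybenzyloxy)methyl]-4-methyl-9-methylidene-2-oxocyclonona-4,7-dien-1-yl]-6-methylhept-5-enyl acetate | CC(=O)OC[C@@H](CCC=C(C)C)[C@H]1C(=O)C/C(C)=C/C/C=C(/COCc2ccc(OC)cc2)C1=C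
F2 | step 20 | C10 trimethylsilyl dienol ether of 38 | CC(=O)OC[C@@H](CCC=C(C)C)[C@H]1[C@@H](O[Si](CC)(CC)CC)C/C(C)=C/C/C=C(/C=O)C1=CO[Si](C)(C)C
F3 | step 14 | C1 methanesulfonate of 25 | CC(C)=CCC[C@H](COC(C)=O)[C@H](OS(C)(=O)=O)C(=C)\C(COCc1ccc(OC)cc1)=C/C/C=C(C)/CCO[Si](C)(C)C(C)(C)C
F4 | step 14 | C2 tert-butyldimethylsilyl ether of 28 | CC(=O)OC[C@@H](CCC=C(C)C)/C=C(CBr)/C(COCc1ccc(OC)cc1)=C\C/C=C(C)/CCO[Si](C)(C)C(C)(C)C
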